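A direct plan would build ring C first as the pyranone Weinreb amide A1, would make the side chain as the silylated bromide A2 by an auxiliary-controlled acetate aldol reaction with methacrolein, would join the two by a Grignard addition, and would close ring A last by Wolff rearrangement and siloxyalkyne benzannulation of the diazo ketone A3 to the silylated flavone A4.
Its weak points would be three.
The aldol addition would leave the only stereocentre to a modest, auxiliary-dependent facial preference and would open a four-step sequence for one six-carbon chain.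
The Grignard addition would have to spare the pyranone, which is itself an acceptor at C4 and at C2/C6.
The benzannulation would need the C2=C3 bond of a 4-pyranone as the 6π partner, a role without precedent, would compete with 1,2-hydride shift in the carbene, and would be run on the most precious material of the route.

Plan of the new route
Retrosynthesis: the two O-allyl groups are cut last; the allylic alcohol goes back to an (R)-epoxide and this to an 8-prenyl group; the C8–C1'' bond is traced back to an O5–C1'' bond (prenyl ether 8); ring C is cut at O1–C2 and C3–C4 into 2',4',6'-trihydroxyacetophenone and an aroyl chloride.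
Rings A and B are bought, ring C is closed first (step 2), and the side chain is placed on the finished core.
Enabling feature: O5 of ring A is peri to the C4 carbonyl, where it forms a chelating site for a europium Lewis acid, and para to C8, with the free C6–H between them; a prenyl group on O5 is therefore passed O5 → C6 → C8 by two [3,3] shifts, and no external electrophile has to choose between C6 and C8.
The stereocentre is set on the finished skeleton by catalyst-controlled epoxidation of the prenyl alkene and kept by an isomerisation that never breaks its C–O bond, as in the presumed biogenesis of this side chain.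
No auxiliary, no organometallic addition to a pyranone, no diazo compound and no ring construction on late material occur.

Key step: step 5

Remark: the D-fructose-derived ketone is assumed to attack alkenes of the type R–CH2–CH=CMe2 in the sense of its spiro transition-state model, which corresponds to the (R)-epoxide; the enantiomeric ketone would be used if the sense proved to be the other. Side-chain carbons are called C1'' (benzylic CH2), C2'' (carbinol) and C3'' (isopropenyl carbon); commercial 3 is a monohydrate and would be dried before use.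

Step 1
Reactants: 1 4-(allyloxy)benzoic acid
Product: 2 4-(allyloxy)benzoyl chloride
Conditions: (COCl)2, DMF (cat.), CH2Cl2, 0 → 23 °C
Reagents that add atoms: oxalyl chloride, O=C(Cl)C(Cl)=O
Why: Standard conversion of a carboxylic acid into its chloride through the chloroiminium salt formed from DMF and oxalyl chloride (Vilsmeier-type activation), which the allyl aryl ether should tolerate.

Step 2
Reactants: 3 2',4',6'-trihydroxyacetophenone; 2 4-(allyloxy)benzoyl chloride
Product: 5 2-[4-(allyloxy)phenyl]-5,7-dihydroxy-4H-chromen-4-one, via diketone 4 (not isolated)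
Conditions: 3, LiN(SiMe3)2 (5 equiv), THF, −78 → −10 °C; then 2, −78 → 23 °C; aq. HCl; then H2SO4 (0.5 %), AcOH, 95 °C
Reagents that add atoms: none
Why: Claisen-type C-acylation of the lithium enolate within the tetraanion of 3 (one-pot variant of the Baker–Venkataraman diketone synthesis) should give the o-hydroxyaryl 1,3-diketone 4, whose acid-catalysed cyclodehydration closes ring C through O1–C2; the two ortho hydroxyls of 3 are equivalent, so closure through either gives the same flavone and makes O5 and O7 different from here on.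

Step 3
Reactants: 5 2-[4-(allyloxy)phenyl]-5,7-dihydroxy-4H-chromen-4-one
Product: 6 7-(allyloxy)-2-[4-(allyloxy)phenyl]-5-hydroxy-4H-chromen-4-one
Conditions: allyl bromide (1.1 equiv), K2CO3, acetone, 56 °C
Reagents that add atoms: allyl bromide, C=CCBr
Why: Williamson ether synthesis at the most acidic hydroxyl: the 7-OH is a vinylogous carboxylic acid and is alkylated by one equivalent of halide, while the 5-OH is held in a hydrogen bond to the C4 carbonyl and stays free.

Step 4
Reactants: 6 7-(allyloxy)-2-[4-(allyloxy)phenyl]-5-hydroxy-4H-chromen-4-one; 7 1-bromo-3-methylbut-2-ene (prenyl bromide)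
Product: 8 7-(allyloxy)-2-[4-(allyloxy)phenyl]-5-[(3-methylbut-2-en-1-yl)oxy]-4H-chromen-4-one
Conditions: 7 (3 equiv), K2CO3 (4 equiv), DMF, 50 °C
Reagents that add atoms: none
Why: Williamson ether synthesis at the only hydroxyl left, the chelated 5-OH, which needs excess halide and a dipolar aprotic solvent; O-alkylation should prevail over C-alkylation for the potassium phenoxide in DMF.

Step 5
Reactants: 8 7-(allyloxy)-2-[4-(allyloxy)phenyl]-5-[(3-methylbut-2-en-1-yl)oxy]-4H-chromen-4-one
Product: 11 7-(allyloxy)-2-[4-(allyloxy)phenyl]-5-hydroxy-8-(3-methylbut-2-en-1-yl)-4H-chromen-4-one, via Claisen dienone 9 (not isolated), via Cope dienone 10 (not isolated)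
Conditions: Eu(fod)3 [fod = 6,6,7,7,8,8,8-heptafluoro-2,2-dimethyloctane-3,5-dionate] (10 mol %), NaHCO3, PhCl, 85 °C
Reagents that add atoms: none
Why: Eu(fod)3 binds the C4 carbonyl and O5 and weakens the O5–C1'' bond, so that a first [3,3] shift (aromatic Claisen rearrangement) carries the prenyl group, inverted, to C6 in dienone 9, and a second [3,3] shift (Cope rearrangement) across C6–C7–C8 carries it on, inverted again and therefore as a normal prenyl group, to C8 in dienone 10, which enolises to the chelated 5-hydroxyflavone 11. The closest known reaction type is the europium-catalysed para-Claisen–Cope rearrangement of 5-O-prenyl ethers of flavanones and flavonols to their 8-prenyl isomers. No ring is closed and no stereocentre remains, since C6 of 9 and C8 of 10 are transient sp3 centres. The step needs the Cope shift of 9 to outrun its enolisation to the 6-(1,1-dimethylallyl) phenol: the congested quaternary carbon between the C5 carbonyl and the C7 allyloxy group drives the second shift, and NaHCO3 keeps traces of acid from catalysing enolisation or ether cleavage. The regiochemistry follows from the topology, because C4a is blocked and, from C6, the only terminus other than O5 within reach of a [3,3] shift is C8. The two allyl aryl ethers lack the chelating carbonyl and should rearrange only far above 85 °C.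

Step 6
Reactants: 11 7-(allyloxy)-2-[4-(allyloxy)phenyl]-5-hydroxy-8-(3-methylbut-2-en-1-yl)-4H-chromen-4-one
Product: 12 7-(allyloxy)-2-[4-(allyloxy)phenyl]-8-{[(2R)-3,3-dimethyloxiran-2-yl]methyl}-5-hydroxy-4H-chromen-4-one
Conditions: D-fructose-derived Shi ketone (1,2:4,5-di-O-isopropylidene-β-D-erythro-hexo-2,3-diulo-2,6-pyranose, 0.3 equiv), Oxone (2KHSO5·KHSO4·K2SO4, 1.4 equiv), K2CO3, Bu4NHSO4 (cat.), MeCN–CH2(OMe)2, aq. Na2B4O7–Na2EDTA buffer (pH 10.5), 0 °C
Reagents that add atoms: potassium peroxymonosulfate (active salt of Oxone), [K+].OOS(=O)(=O)[O-]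
Why: Shi epoxidation: the chiral dioxirane formed from the ketone and peroxymonosulfate transfers oxygen through a spiro transition state to one face of the trisubstituted, electron-rich prenyl alkene, which sets the only stereocentre (R) under catalyst control, while the monosubstituted allyl ether alkenes and the electron-poor C2=C3 bond react far more slowly and the allyl group on O7 keeps that oxygen from opening the epoxide.

Step 7
Reactants: 12 7-(allyloxy)-2-[4-(allyloxy)phenyl]-8-{[(2R)-3,3-dimethyloxiran-2-yl]methyl}-5-hydroxy-4H-chromen-4-one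
Product: 13 7-(allyloxy)-2-[4-(allyloxy)phenyl]-5-hydroxy-8-[(2R)-2-hydroxy-3-methylbut-3-en-1-yl]-4H-chromen-4-one
Conditions: Al(OiPr)3 (3 equiv), toluene, 100 °C; aq. potassium sodium tartrate
Reagents that add atoms: none
Why: Aluminium-alkoxide-mediated isomerisation of a 2,2-dimethyloxirane to an isopropenyl carbinol: aluminium bound to the epoxide oxygen weakens the bond to the tertiary C3'' and an isopropoxide ligand takes a proton from a methyl group in a cyclic syn-elimination, so that the C2''–O bond is never broken and the configuration is retained; one equivalent of the reagent is taken up by the chelated 5-OH.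

Step 8
Reactants: 13 7-(allyloxy)-2-[4-(allyloxy)phenyl]-5-hydroxy-8-[(2R)-2-hydroxy-3-methylbut-3-en-1-yl]-4H-chromen-4-one
Product: 14 (R)-5,7-dihydroxy-8-(2-hydroxy-3-methylbut-3-en-1-yl)-2-(4-hydroxyphenyl)-4H-chromen-4-one (CNP0315675.1)
Conditions: Pd(PPh3)4 (5 mol %), morpholine (6 equiv), THF, 23 °C; aq. NH4Cl
Reagents that add atoms: none
Why: Tsuji–Trost deallylation: zerovalent palladium ionises both allyl aryl ethers to π-allyl complexes and phenoxides and morpholine takes up the allyl groups, under neutral conditions that neither ionise the unactivated secondary allylic alcohol nor protonate the isopropenyl group, which acid would cyclise onto O7.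

Compound list
1 | 4-(allyloxy)benzoic acid | C=CCOc1ccc(C(=O)O)cc1 | starting material
2 | 4-(allyloxy)benzoyl chloride | C=CCOc1ccc(C(=O)Cl)cc1 | intermediate
3 | 2',4',6'-trihydroxyacetophenone | CC(=O)c1c(O)cc(O)cc1O | starting material
4 | 1-[4-(allyloxy)phenyl]-3-(2,4,6-trihydroxyphenyl)propane-1,3-dione (not isolated) | O=C(CC(=O)c1ccc(OCC=C)cc1)c1c(O)cc(O)cc1O | intermediate
5 | 2-[4-(allyloxy)phenyl]-5,7-dihydroxy-4H-chromen-4-one | C=CCOc1ccc(-c2cc(=O)c3c(O)cc(O)cc3o2)cc1 | intermediate
6 | 7-(allyloxy)-2-[4-(allyloxy)phenyl]-5-hydroxy-4H-chromen-4-one | C=CCOc1ccc(-c2cc(=O)c3c(O)cc(OCC=C)cc3o2)cc1 | intermediate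
7 | 1-bromo-3-methylbut-2-ene (prenyl bromide) | CC(C)=CCBr | starting material
8 | 7-(allyloxy)-2-[4-(allyloxy)phenyl]-5-[(3-methylbut-2-en-1-yl)oxy]-4H-chromen-4-one | CC(C)=CCOc1cc(OCC=C)cc2oc(-c3ccc(OCC=C)cc3)cc(=O)c12 | intermediate
9 | Claisen dienone: 7-(allyloxy)-2-[4-(allyloxy)phenyl]-6-(2-methylbut-3-en-2-yl)-4H-chromene-4,5(6H)-dione (both enantiomers; not isolated) | C=CC(C)(C)C1C(=O)C2=C(C=C1OCC=C)OC(-c1ccc(OCC=C)cc1)=CC2=O | intermediate
10 | Cope dienone: 7-(allyloxy)-2-[4-(allyloxy)phenyl]-8-(3-methylbut-2-en-1-yl)-4H-chromene-4,5(8H)-dione (both enantiomers; not isolated) | CC(C)=CCC1C(OCC=C)=CC(=O)C2=C1OC(-c1ccc(OCC=C)cc1)=CC2=O | intermediate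
11 | 7-(allyloxy)-2-[4-(allyloxy)phenyl]-5-hydroxy-8-(3-methylbut-2-en-1-yl)-4H-chromen-4-one | CC(C)=CCc1c(OCC=C)cc(O)c2c(=O)cc(-c3ccc(OCC=C)cc3)oc12 | intermediate
12 | 7-(allyloxy)-2-[4-(allyloxy)phenyl]-8-{[(2R)-3,3-dimethyloxiran-2-yl]methyl}-5-hydroxy-4H-chromen-4-one | CC1(C)O[C@@H]1Cc1c(OCC=C)cc(O)c2c(=O)cc(-c3ccc(OCC=C)cc3)oc12 | intermediate
13 | 7-(allyloxy)-2-[4-(allyloxy)phenyl]-5-hydroxy-8-[(2R)-2-hydroxy-3-methylbut-3-en-1-yl]-4H-chromen-4-one | C=C(C)[C@H](O)Cc1c(OCC=C)cc(O)c2c(=O)cc(-c3ccc(OCC=C)cc3)oc12 | intermediate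
14 | (R)-5,7-dihydroxy-8-(2-hydroxy-3-methylbut-3-en-1-yl)-2-(4-hydroxyphenyl)-4H-chromen-4-one (CNP0315675.1) | C=C(C)[C@H](O)Cc1c(O)cc(O)c2c(=O)cc(-c3ccc(O)cc3)oc12 | target

Total step count: 8. Longest linear sequence: 8 steps (1 → 14); 7 steps counted from 3.

Steps most likely to fail

Step 5. Dienone 9 might enolise before the second shift, which would end at the 6-(1,1-dimethylallyl) phenol, or the Lewis acid might cleave the prenyl ether back to 6. The fallback sets out from 3 and comes back to the route at 14; it fixes the position of the prenyl group by steric differentiation of the hydroxyls instead of by relay. C-Prenylation of 3 with 7 in aqueous KOH at 0 °C would give 2,4,6-trihydroxy-3-prenylacetophenone F1. Allyl bromide (2.1 equiv) and K2CO3 in acetone would etherify the two less hindered hydroxyls and leave the one between the prenyl and acetyl groups, to give 4,6-bis(allyloxy)-2-hydroxy-3-prenylacetophenone F2. C-Acylation of its dianion (LiN(SiMe3)2, THF, −78 °C) with 2 would give the diketone F3, and p-TsOH (cat.) in toluene at 60 °C would close ring C through the only free hydroxyl to 5,7,4'-tri-O-allyl-8-prenylapigenin F4. The conditions of steps 6, 7 and 8 would then give the epoxide F5, the carbinol F6 and, by loss of all three allyl groups, 14.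

Step 7. The aluminium Lewis acid might open the epoxide to a free tertiary cation, which would end in hydride shift to the isopropyl ketone or in attack of the O7 ether oxygen with loss of its allyl group, or the aluminium chelate of the 5-OH might resist work-up. The fallback runs from 12 to 13 and breaks the C3''–O bond homolytically instead. Cp2TiCl (trivalent titanium, made in the flask from Cp2TiCl2 and Mn dust, THF, 23 °C) would open the epoxide to the tertiary C3'' radical, a second Cp2TiCl would trap it, and β-hydride elimination from a methyl group would give the same isopropenyl carbinol with the C2''–O bond intact. No cation and no new compound would be involved.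

Step 6. The facial selectivity might be low, or the dioxirane might oxidise the electron-rich ring A or an allyl ether. The fallback runs from 11 to 13 and sets the stereocentre by reduction of a ketone instead of by oxygen transfer to the alkene. m-CPBA (NaHCO3, CH2Cl2, 0 °C) would give the racemic epoxide F7, Al(OiPr)3 as in step 7 the racemic carbinol F8, and Dess–Martin periodinane the isopropenyl ketone F9. (S)-2-Methyl-CBS-oxazaborolidine with catecholborane (toluene, −78 °C) would reduce F9 to 13, with the isopropenyl group as the large and the arylmethyl group as the small substituent.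

Further compounds
F1 | step 5 | 1-[2,4,6-trihydroxy-3-(3-methylbut-2-en-1-yl)phenyl]ethan-1-one | CC(=O)c1c(O)cc(O)c(CC=C(C)C)c1O
F2 | step 5 | 1-[4,6-bis(allyloxy)-2-hydroxy-3-(3-methylbut-2-en-1-yl)phenyl]ethan-1-one | CC(=O)c1c(O)c(CC=C(C)C)c(OCC=C)cc1OCC=C
F3 | step 5 | 1-[4,6-bis(allyloxy)-2-hydroxy-3-(3-methylbut-2-en-1-yl)phenyl]-3-[4-(allyloxy)phenyl]propane-1,3-dione | CC(C)=CCc1c(O)c(C(=O)CC(=O)c2ccc(OCC=C)cc2)c(OCC=C)cc1OCC=C
F4 | step 5 | 5,7-bis(allyloxy)-2-[4-(allyloxy)phenyl]-8-(3-methylbut-2-en-1-yl)-4H-chromen-4-one | CC(C)=CCc1c(OCC=C)cc(OCC=C)c2c(=O)cc(-c3ccc(OCC=C)cc3)oc12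
F5 | step 5 | 5,7-bis(allyloxy)-2-[4-(allyloxy)phenyl]-8-{[(2R)-3,3-dimethyloxiran-2-yl]methyl}-4H-chromen-4-one | CC1(C)O[C@@H]1Cc1c(OCC=C)cc(OCC=C)c2c(=O)cc(-c3ccc(OCC=C)cc3)oc12
F6 | step 5 | 5,7-bis(allyloxy)-2-[4-(allyloxy)phenyl]-8-[(2R)-2-hydroxy-3-methylbut-3-en-1-yl]-4H-chromen-4-one | C=C(C)[C@H](O)Cc1c(OCC=C)cc(OCC=C)c2c(=O)cc(-c3ccc(OCC=C)cc3)oc12
F0 | step 7 | none | none
F7 | step 6 | rac-7-(allyloxy)-2-[4-(allyloxy)phenyl]-8-[(3,3-dimethyloxiran-2-yl)methyl]-5-hydroxy-4H-chromen-4-one | CC1(C)OC1Cc1c(OCC=C)cc(O)c2c(=O)cc(-c3ccc(OCC=C)cc3)oc12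
F8 | step 6 | rac-7-(allyloxy)-2-[4-(allyloxy)phenyl]-5-hydroxy-8-(2-hydroxy-3-methylbut-3-en-1-yl)-4H-chromen-4-one | C=C(C)C(O)Cc1c(OCC=C)cc(O)c2c(=O)cc(-c3ccc(OCC=C)cc3)oc12
F9 | step 6 | 7-(allyloxy)-2-[4-(allyloxy)phenyl]-5-hydroxy-8-(3-methyl-2-oxobut-3-en-1-yl)-4H-chromen-4-one | C=C(C)C(=O)Cc1c(OCC=C)cc(O)c2c(=O)cc(-c3ccc(OCC=C)cc3)oc12
A1 | direct plan | N-methoxy-N-methyl-4-oxo-6-[4-(triisopropylsilyloxy)phenyl]-4H-pyran-2-carboxamide | CON(C)C(=O)c1cc(=O)cc(-c2ccc(O[Si](C(C)C)(C(C)C)C(C)C)cc2)o1
A2 | direct plan | (R)-5-bromo-3-(tert-butyldimethylsilyloxy)-2-methylpent-1-ene | C=C(C)[C@H](O[Si](C)(C)C(C)(C)C)CCBr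
A3 | direct plan | (R)-2-diazo-4-(tert-butyldimethylsilyloxy)-5-methyl-1-{4-oxo-6-[4-(triisopropylsilyloxy)phenyl]-4H-pyran-2-yl}hex-5-en-1-one | C=C(C)[C@H](O[Si](C)(C)C(C)(C)C)CC(=[N+]=[N-])C(=O)c1cc(=O)cc(-c2ccc(O[Si](C(C)C)(C(C)C)C(C)C)cc2)o1
A4 | direct plan | (R)-8-[2-(tert-butyldimethylsilyloxy)-3-methylbut-3-enyl]-5-hydroxy-7-(triisopropylsilyloxy)-2-[4-(triisopropylsilyloxy)phenyl]-4H-chromen-4-one | C=C(C)[C@H](O[Si](C)(C)C(C)(C)C)Cc1c(O[Si](C(C)C)(C(C)C)C(C)C)cc(O)c2c(=O)cc(-c3ccc(O[Si](C(C)C)(C(C)C)C(C)C)cc3)oc12
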